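The 3,7-dioxabicyclo[3.3.0]octane core (fusion C1/C5, aryl carbons C2/C6, O3/O7, methylenes C4/C8) is cut at C1–C2 and C4–C5. The key step exploits the benzylic ether unit C2–O3–C4 of the first tetrahydrofuran ring, which is a masked carbonyl ylide of 3,4,5-trimethoxybenzaldehyde, and the second ring, which is a butenolide (C1=C5, lactone carbon C8, stereocentre C6). One [3+2] cycloaddition forms both bonds, closes the first ring cis onto the lactone and sets C1, C2 and C5 from C6. The precursors are a silylmethyl chlorobenzyl ether and the benzyl-protected (S)-butenolide; lactone reduction and debenzylation finish the route.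

Key step: step 6

Assumption: the zinc–ProPhenol alkynylation is taken to deliver the alkynyl group to the Si face of aldehyde 2 with the (S,S)-ligand; if Mosher ester analysis of 4 shows the opposite sense, the equally available (R,R)-ligand is used with no other change.

Step 1
Reactants: 1 3-hydroxy-4,5-dimethoxybenzaldehyde
Product: 2 3-(benzyloxy)-4,5-dimethoxybenzaldehyde
Conditions: BnBr, K2CO3, DMF, rt
Reagents that add atoms: benzyl bromide, BrCc1ccccc1
Why: Williamson etherification of the only phenol (phenoxide SN2 on benzyl bromide) gives a benzyl ether that tolerates the later fluoride, hydride and Lewis acid steps, which a silyl ether would not; no stereocentre is formed.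

Step 2
Reactants: 2 3-(benzyloxy)-4,5-dimethoxybenzaldehyde; 3 methyl propiolate
Product: 4 methyl (R)-4-[3-(benzyloxy)-4,5-dimethoxyphenyl]-4-hydroxybut-2-ynoate
Conditions: Me2Zn, (S,S)-ProPhenol (10 mol%), Ph3P=O (20 mol%), toluene, 4 °C; aq. NH4Cl
Reagents that add atoms: none
Why: Catalytic enantioselective alkynylation of an aryl aldehyde by a zinc alkynylide (dinuclear zinc–ProPhenol catalysis, established for methyl propiolate) should set C6 by ligand-controlled Si-face delivery; the centre is R in 4 and becomes S in 5 and 6 only because the CIP rank of alkynyl versus aryl reverses, not the geometry.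

Step 3
Reactants: 4 methyl (R)-4-[3-(benzyloxy)-4,5-dimethoxyphenyl]-4-hydroxybut-2-ynoate
Product: 6 (S)-5-[3-(benzyloxy)-4,5-dimethoxyphenyl]furan-2(5H)-one, via hydroxy enoate 5 (not isolated)
Conditions: H2 (1 atm), Pd/CaCO3–Pb(OAc)2 (Lindlar catalyst), quinoline, EtOAc, rt; then PPTS (cat.), CH2Cl2, rt
Reagents that add atoms: none
Why: Lindlar semihydrogenation gives the (Z)-enoate, whose cis geometry places the hydroxyl next to the ester so that acid-catalysed lactonisation closes the butenolide; the C6–O bond is untouched and base is avoided, so the configuration should be retained.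

Step 4
Reactants: 7 3,4,5-trimethoxybenzaldehyde; 8 (trimethylsilyl)methanol
Product: 9 3,4,5-trimethoxybenzaldehyde bis[(trimethylsilyl)methyl] acetal
Conditions: 8 (2.2 equiv in all), TsOH·H2O (cat.), benzene, reflux, Dean–Stark trap; Et3N quench, excess 8 removed in vacuo
Reagents that add atoms: (trimethylsilyl)methanol (second equivalent of 8), C[Si](C)(C)CO
Why: Acid-catalysed acetalisation takes up two molecules of the alcohol per aldehyde with loss of one molecule of water and is driven to completion by azeotropic removal of that water; no stereocentre is formed.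

Step 5
Reactants: 9 3,4,5-trimethoxybenzaldehyde bis[(trimethylsilyl)methyl] acetal
Product: 10 chloro(3,4,5-trimethoxyphenyl)methyl (trimethylsilyl)methyl ether (racemic)
Conditions: AcCl, SOCl2 (cat.), CH2Cl2, 0 °C to rt; volatiles removed in vacuo, used crude at once
Reagents that add atoms: acetyl chloride, CC(=O)Cl
Why: Acyl chloride cleavage of an acetal to an α-chloro ether (one alkoxy group is acylated and leaves, chloride captures the aryl-stabilised oxocarbenium ion) avoids water, which this ionisable ether would not survive; the chloro-bearing centre is racemic and becomes planar in step 6.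

Step 6
Reactants: 6 (S)-5-[3-(benzyloxy)-4,5-dimethoxyphenyl]furan-2(5H)-one; 10 chloro(3,4,5-trimethoxyphenyl)methyl (trimethylsilyl)methyl ether
Product: 12 (1S,2S,5R,6S)-6-[3-(benzyloxy)-4,5-dimethoxyphenyl]-2-(3,4,5-trimethoxyphenyl)-3,7-dioxabicyclo[3.3.0]octan-8-one, via carbonyl ylide 11 (not isolated)
Conditions: CsF (dried), MeCN, 0 °C to rt, slow addition of 10 (excess)
Reagents that add atoms: none
Why: Loss of chloride from 10 gives an aryl-stabilised oxocarbenium ion, fluoride removes the silyl group (1,3-elimination), and the non-stabilised carbonyl ylide 11 adds in a concerted, suprafacial [3+2] dipolar cycloaddition (ylide HOMO, butenolide LUMO) across C1=C5 of 6. The closest known reaction type is the fluoride-induced generation of such ylides from α-chloroalkyl silylmethyl ethers and their cycloaddition to acrylates, fumarates and enones, applied here to a cyclic enoate. Ring C1–C2–O3–C4–C5 closes by intermolecular cycloaddition, with C4–C5 and C1–C2 formed in one step on the same alkene face, which makes the fusion to the lactone ring cis. C1 and C5 are controlled by the C6 stereocentre, because the ylide should approach the face anti to the C6 aryl group; C2 is controlled by the exo orientation in which the ylide aryl points away from the lactone ring and its carbonyl group. The step needs regioselectivity (nucleophilic CH2 terminus to the β-carbon C5, which carries the larger LUMO coefficient of the enoate, benzylic terminus to C1), π-facial selectivity (secured by the γ-aryl group on C6) and exo selectivity (secured only by steric and dipole repulsion between the aryl group and the lactone, the least certain element). Slow addition of 10 at 0 °C keeps the ylide concentration low and limits exposure of the base-sensitive C6–H of 6 to fluoride.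

Step 7
Reactants: 12 (1S,2S,5R,6S)-6-[3-(benzyloxy)-4,5-dimethoxyphenyl]-2-(3,4,5-trimethoxyphenyl)-3,7-dioxabicyclo[3.3.0]octan-8-one
Product: 13 (1S,2S,5R,6S)-6-[3-(benzyloxy)-4,5-dimethoxyphenyl]-2-(3,4,5-trimethoxyphenyl)-3,7-dioxabicyclo[3.3.0]octan-8-ol (anomeric mixture at C8)
Conditions: iBu2AlH, CH2Cl2, −78 °C; aq. KNaC4H4O6 work-up
Reagents that add atoms: none
Why: Partial reduction of a lactone with iBu2AlH at low temperature stops at the tetrahedral aluminium hemiacetal, which gives the lactol on work-up; C1, C2, C5 and C6 are not involved, and the new C8 centre is removed in step 8.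

Step 8
Reactants: 13 (1S,2S,5R,6S)-6-[3-(benzyloxy)-4,5-dimethoxyphenyl]-2-(3,4,5-trimethoxyphenyl)-3,7-dioxabicyclo[3.3.0]octan-8-ol
Product: 14 (1R,2S,5R,6S)-6-[3-(benzyloxy)-4,5-dimethoxyphenyl]-2-(3,4,5-trimethoxyphenyl)-3,7-dioxabicyclo[3.3.0]octane
Conditions: Et3SiH, BF3·OEt2, CH2Cl2, −78 to −40 °C
Reagents that add atoms: none
Why: Ionic hydrogenation of a lactol (BF3·OEt2 ionises the anomeric hydroxyl to the cyclic C8=O7 oxocarbenium ion and Et3SiH delivers hydride) turns C8 into CH2 without creating a stereocentre, and the low temperature should keep the benzylic ether carbons C2 and C6 from ionising.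

Step 9
Reactants: 14 (1R,2S,5R,6S)-6-[3-(benzyloxy)-4,5-dimethoxyphenyl]-2-(3,4,5-trimethoxyphenyl)-3,7-dioxabicyclo[3.3.0]octane
Product: 15 (1R,2S,5R,6S)-6-(3-hydroxy-4,5-dimethoxyphenyl)-2-(3,4,5-trimethoxyphenyl)-3,7-dioxabicyclo[3.3.0]octane (CNP0181235.1)
Conditions: H2 (1 atm), Pd/C, EtOAc, rt, stopped after one equivalent of H2
Reagents that add atoms: none
Why: Hydrogenolysis of an aryl benzyl ether over Pd/C under neutral conditions is much faster than cleavage of the dialkyl benzylic C2–O3 and C6–O7 bonds, so the phenol should be freed without touching the four stereocentres.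

Compound list
1 | 3-hydroxy-4,5-dimethoxybenzaldehyde | COc1cc(C=O)cc(O)c1OC | starting material
2 | 3-(benzyloxy)-4,5-dimethoxybenzaldehyde | COc1cc(C=O)cc(OCc2ccccc2)c1OC | intermediate
3 | methyl propiolate | C#CC(=O)OC | starting material
4 | methyl (R)-4-[3-(benzyloxy)-4,5-dimethoxyphenyl]-4-hydroxybut-2-ynoate | COC(=O)C#C[C@@H](c1cc(OCc2ccccc2)c(OC)c(OC)c1)O | intermediate
5 | methyl (S,Z)-4-[3-(benzyloxy)-4,5-dimethoxyphenyl]-4-hydroxybut-2-enoate | COC(=O)/C=C\[C@@H](c1cc(OCc2ccccc2)c(OC)c(OC)c1)O | intermediate (not isolated)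
6 | (S)-5-[3-(benzyloxy)-4,5-dimethoxyphenyl]furan-2(5H)-one | O=C1C=C[C@@H](c2cc(OCc3ccccc3)c(OC)c(OC)c2)O1 | intermediate
7 | 3,4,5-trimethoxybenzaldehyde | COc1cc(C=O)cc(OC)c1OC | starting material
8 | (trimethylsilyl)methanol | C[Si](C)(C)CO | starting material
9 | 3,4,5-trimethoxybenzaldehyde bis[(trimethylsilyl)methyl] acetal | COc1cc(cc(OC)c1OC)C(OC[Si](C)(C)C)OC[Si](C)(C)C | intermediate
10 | chloro(3,4,5-trimethoxyphenyl)methyl (trimethylsilyl)methyl ether (racemic) | COc1cc(cc(OC)c1OC)C(Cl)OC[Si](C)(C)C | intermediate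
11 | carbonyl ylide of 3,4,5-trimethoxybenzaldehyde (ArCH=O(+)–CH2(−)) | COc1cc(cc(OC)c1OC)C=[O+][CH2-] | intermediate (not isolated)
12 | (1S,2S,5R,6S)-6-[3-(benzyloxy)-4,5-dimethoxyphenyl]-2-(3,4,5-trimethoxyphenyl)-3,7-dioxabicyclo[3.3.0]octan-8-one (cis-fused, both aryl groups exo) | COc1cc(cc(OC)c1OC)[C@H]2OC[C@H]3[C@@H]2C(=O)O[C@@H]3c1cc(OCc4ccccc4)c(OC)c(OC)c1 | intermediate
13 | (1S,2S,5R,6S)-6-[3-(benzyloxy)-4,5-dimethoxyphenyl]-2-(3,4,5-trimethoxyphenyl)-3,7-dioxabicyclo[3.3.0]octan-8-ol (anomeric mixture at C8) | COc1cc(cc(OC)c1OC)[C@H]2OC[C@H]3[C@@H]2C(O)O[C@@H]3c1cc(OCc4ccccc4)c(OC)c(OC)c1 | intermediate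
14 | (1R,2S,5R,6S)-6-[3-(benzyloxy)-4,5-dimethoxyphenyl]-2-(3,4,5-trimethoxyphenyl)-3,7-dioxabicyclo[3.3.0]octane | COc1cc(cc(OC)c1OC)[C@H]2OC[C@H]3[C@@H]2CO[C@@H]3c1cc(OCc4ccccc4)c(OC)c(OC)c1 | intermediate
15 | (1R,2S,5R,6S)-6-(3-hydroxy-4,5-dimethoxyphenyl)-2-(3,4,5-trimethoxyphenyl)-3,7-dioxabicyclo[3.3.0]octane | COc1cc([C@H]2OC[C@H]3[C@@H]2CO[C@@H]3c2cc(OC)c(OC)c(OC)c2)cc(O)c1OC | target

Total step count: 9. Longest linear sequence: 7 steps (1, 2, 3, 6, 7, 8, 9); steps 4 and 5 form the second branch.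

Steps most likely to fail

1. Step 6. The cycloaddition may fail through weak exo/endo discrimination at C2, through self-consumption of the ylide (closure to the aryl oxirane or capture by liberated aldehyde), and through fluoride-mediated deprotonation at C6 that erodes enantiomeric purity. The fallback sets out from 6, uses 10 as an electrophile, and comes back to the route at 12; it makes the two bonds one after the other and needs no fluoride. Conjugate addition of a vinyl cuprate (CH2=CHMgBr, CuBr·SMe2, Me3SiCl, THF, −78 °C) anti to the C6 aryl group should give (4R,5S)-5-[3-(benzyloxy)-4,5-dimethoxyphenyl]-4-vinyldihydrofuran-2(3H)-one F1. Oxidative cleavage (OsO4 cat., NaIO4, 2,6-lutidine, dioxane/H2O) should give (2S,3S)-2-[3-(benzyloxy)-4,5-dimethoxyphenyl]-5-oxotetrahydrofuran-3-carbaldehyde F2, which is reduced at once (NaBH4, MeOH, 0 °C, acetic acid quench) to (4R,5S)-5-[3-(benzyloxy)-4,5-dimethoxyphenyl]-4-(hydroxymethyl)dihydrofuran-2(3H)-one F3. O-Alkylation with 10 (iPr2NEt, CH2Cl2, 0 °C) should give the mixed acetal (4R,5S)-5-[3-(benzyloxy)-4,5-dimethoxyphenyl]-4-({(3,4,5-trimethoxyphenyl)[(trimethylsilyl)methoxy]methoxy}methyl)dihydrofuran-2(3H)-one F4. Enolisation (LiN(iPr)2, Me3SiCl, THF, −78 °C) gives the ketene silyl acetal (4R,5S)-5-[3-(benzyloxy)-4,5-dimethoxyphenyl]-4-({(3,4,5-trimethoxyphenyl)[(trimethylsilyl)methoxy]methoxy}methyl)-2-(trimethylsilyloxy)-4,5-dihydrofuran F5. Me3SiOTf (cat., CH2Cl2, −78 °C) then ionises the acetal; only loss of the silylmethoxy group leads on to ring closure, the other ionisation being reversible. C1–C2 closes by an intramolecular Mukaiyama-type addition of the ketene acetal to the oxocarbenium ion, the tether enforcing the cis fusion and the aryl group expected on the exo side, to give 12.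

2. Step 2. The alkynylation may give insufficient facial selectivity or the opposite sense, and methyl transfer from Me2Zn may compete. The fallback sets out from 2 and comes back to the route at 6, replacing steps 2 and 3. A Stetter reaction with methyl acrylate (3-benzyl-5-(2-hydroxyethyl)-4-methylthiazolium chloride, Et3N, EtOH, 70 °C) should give methyl 4-[3-(benzyloxy)-4,5-dimethoxyphenyl]-4-oxobutanoate F6. Noyori transfer hydrogenation (RuCl[(S,S)-TsDPEN](p-cymene), HCO2H/Et3N, rt), whose sense for aryl alkyl ketones is well defined, should give methyl (S)-4-[3-(benzyloxy)-4,5-dimethoxyphenyl]-4-hydroxybutanoate F7. Lactonisation (TsOH cat., toluene, rt) gives (S)-5-[3-(benzyloxy)-4,5-dimethoxyphenyl]dihydrofuran-2(3H)-one F8. α-Selenenylation (LiN(SiMe3)2, PhSeBr, THF, −78 °C) gives (5S)-5-[3-(benzyloxy)-4,5-dimethoxyphenyl]-3-(phenylselanyl)dihydrofuran-2(3H)-one F9, and oxidation with syn elimination of the selenoxide (H2O2, CH2Cl2, 0 °C) gives 6.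

3. Step 8. The Lewis acid may ionise the benzylic ether bonds C2–O3 or C6–O7, causing epimerisation or reductive ring opening. The fallback sets out from 12 and comes back to the route at 14, replacing steps 7 and 8 with a sequence that uses no Lewis acid. LiAlH4 (THF, 0 °C) should open the lactone to (S)-[3-(benzyloxy)-4,5-dimethoxyphenyl][(3R,4R,5S)-4-(hydroxymethyl)-5-(3,4,5-trimethoxyphenyl)tetrahydrofuran-3-yl]methanol F10. Selective sulfonylation of the primary hydroxyl (MsCl, pyridine, 0 °C to rt) gives the primary methanesulfonate of F10 F11. The C6 hydroxyl then displaces the sulfonate in an intramolecular SN2 etherification at the primary carbon C8, with retention at C6, closing ring C1–C5–C6–O7–C8 to give 14.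

Further compounds
F1 | step 6 | (4R,5S)-5-[3-(benzyloxy)-4,5-dimethoxyphenyl]-4-vinyldihydrofuran-2(3H)-one | C=C[C@H]1CC(=O)O[C@@H]1c1cc(OCc2ccccc2)c(OC)c(OC)c1
F2 | step 6 | (2S,3S)-2-[3-(benzyloxy)-4,5-dimethoxyphenyl]-5-oxotetrahydrofuran-3-carbaldehyde | O=C[C@H]1CC(=O)O[C@@H]1c1cc(OCc2ccccc2)c(OC)c(OC)c1
F3 | step 6 | (4R,5S)-5-[3-(benzyloxy)-4,5-dimethoxyphenyl]-4-(hydroxymethyl)dihydrofuran-2(3H)-one | OC[C@H]1CC(=O)O[C@@H]1c1cc(OCc2ccccc2)c(OC)c(OC)c1
F4 | step 6 | (4R,5S)-5-[3-(benzyloxy)-4,5-dimethoxyphenyl]-4-({(3,4,5-trimethoxyphenyl)[(trimethylsilyl)methoxy]methoxy}methyl)dihydrofuran-2(3H)-one (mixture at the acetal carbon) | COc1cc(cc(OC)c1OC)C(OC[Si](C)(C)C)OC[C@H]1CC(=O)O[C@@H]1c1cc(OCc2ccccc2)c(OC)c(OC)c1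
F5 | step 6 | (4R,5S)-5-[3-(benzyloxy)-4,5-dimethoxyphenyl]-4-({(3,4,5-trimethoxyphenyl)[(trimethylsilyl)methoxy]methoxy}methyl)-2-(trimethylsilyloxy)-4,5-dihydrofuran (ketene silyl acetal of F4) | COc1cc(cc(OC)c1OC)C(OC[Si](C)(C)C)OC[C@H]1C=C(O[Si](C)(C)C)O[C@@H]1c1cc(OCc2ccccc2)c(OC)c(OC)c1
F6 | step 2 | methyl 4-[3-(benzyloxy)-4,5-dimethoxyphenyl]-4-oxobutanoate | COC(=O)CCC(=O)c1cc(OCc2ccccc2)c(OC)c(OC)c1
F7 | step 2 | methyl (S)-4-[3-(benzyloxy)-4,5-dimethoxyphenyl]-4-hydroxybutanoate | COC(=O)CC[C@@H](c1cc(OCc2ccccc2)c(OC)c(OC)c1)O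
F8 | step 2 | (S)-5-[3-(benzyloxy)-4,5-dimethoxyphenyl]dihydrofuran-2(3H)-one | O=C1CC[C@@H](c2cc(OCc3ccccc3)c(OC)c(OC)c2)O1
F9 | step 2 | (5S)-5-[3-(benzyloxy)-4,5-dimethoxyphenyl]-3-(phenylselanyl)dihydrofuran-2(3H)-one (mixture at C3) | O=C1C([Se]c2ccccc2)C[C@@H](c2cc(OCc3ccccc3)c(OC)c(OC)c2)O1
F10 | step 8 | (S)-[3-(benzyloxy)-4,5-dimethoxyphenyl][(3R,4R,5S)-4-(hydroxymethyl)-5-(3,4,5-trimethoxyphenyl)tetrahydrofuran-3-yl]methanol | COc1cc(cc(OC)c1OC)[C@H]2OC[C@@H]([C@@H]2CO)[C@H](O)c1cc(OCc3ccccc3)c(OC)c(OC)c1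
F11 | step 8 | primary methanesulfonate of F10 | COc1cc(cc(OC)c1OC)[C@H]2OC[C@@H]([C@@H]2COS(C)(=O)=O)[C@H](O)c1cc(OCc3ccccc3)c(OC)c(OC)c1
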